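Remark on the chemistry: ring positions are given in flavone numbering (O1, C2, C3, C4, C4a, C5 to C8, C8a) also for open-chain precursors. The target is achiral; the only stereo-element on the route is the Z alkene of 13, 14 and 16, which disappears on cyclisation.

## The problem

The target 23 is a 2-aryl-chromen-4-one with a fully substituted ring A. C5 carries OH, C6 OMe, C7 OH and C8 the isovalerate, and ring C carries a 3-methoxy group beside the 4-methoxyphenyl group at C2. There is no stereocentre, so nothing has to be controlled stereochemically. The difficulty is regiochemical: four contiguous ring A oxygens in three different states (free, methylated, acylated) must be told apart, and the acyl group must end on O8 only. The aryl ester is the fragile group. It sits beside the free 7-OH, so base, nucleophiles or strong Lewis acids can hydrolyse it or move it to O7; it must be introduced late and followed only by neutral operations. Intermediates with free oxygens at C5 and C8 are para-hydroquinones and oxidise easily. The 5-OH is hydrogen-bonded to C4=O, which makes it the least nucleophilic phenol and makes a 5-O-benzyl ether the easiest one to cleave by chelation. The feature that opens the route is that O1 and the C4 carbonyl sit on the adjacent carbons C8a and C4a. These are the two carbons of an aryne, and if C8 is kept as C–H that aryne has an oxygen neighbour on one side only (C5), which decides where a nucleophile adds. Leaving O8 out also makes the ring A phenol symmetrical.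

## Retrosynthesis

**23 to 22 (O7–benzyl).** The last bond cut is the benzyl ether at O7. The 7-OH is the most acidic and most nucleophilic phenol of the flavone, so it has to stay masked while O8 is acylated. Hydrogenolysis is the one deprotection that is neutral enough to follow the ester. The forward step must spare the ester and the C2–C3 double bond.

**22 to 20 and 21 (O8–acyl).** The ester is cut to hydroquinone 20 and isovaleryl chloride 21. In 20 the 5-OH is chelated and the 7-oxygen is benzylated, so the 8-OH is the only phenol free to react. The forward step needs only mild, base-limited acylation.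

**20 to 18 (C8–O).** The C8 oxygen is removed to give the 5-hydroxyflavone 18. This cut is preferred over carrying O8 from the start, because an aryne with oxygen on both flanks would lose its regiochemical bias and the ring A precursor would lose its symmetry. In 18 C8 is the only unsubstituted ring A carbon and lies para to the 5-OH, so an Elbs persulfate oxidation has no regiochemical choice.

**18 to 17 (O5–benzyl) and 17 to 16 (O1–C2).** The 5-OH is traced to the bis-benzyl ether 17; the peri relation to C4=O allows selective cleavage. Flavone 17 is opened at O1–C2 to the 2'-hydroxy-alpha-methoxychalcone 16. The forward step is an oxidative cyclisation, for which iodine in DMSO is the standard reagent.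

**16 to 10 and 14 (O1–C8a and C4–C4a).** Both bonds that join ring A to the three-carbon chain are cut at once. This gives the silylaryl triflate 10 (the precursor of aryne 15) and the alpha-methoxycinnamic acid 14. Compared with a Friedel–Crafts or Fries route, this places the acyl group and the phenol oxygen in one operation, without Lewis acids that endanger benzyl ethers. The forward reaction must deliver the carboxylate oxygen to C8a and the acyl carbon to C4a; the lone flanking benzyloxy group of 15 is there to secure this.

**10 to 7 to 6.** The triflate and the ortho silyl group of 10 come from bromophenol 7 by O-silylation, bromine–lithium exchange with retro-Brook shift, and triflation. Bromophenol 7 comes from phenol 6 by monobromination. Phenol 6 is symmetrical, so the two ortho positions are equivalent and no regiochemical question arises.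

**6 to 4 to 3 to 2 to 1.** The phenol oxygen of 6 is traced to the formyl group of aldehyde 4 (Baeyer–Villiger oxidation through formate 5). Aldehyde 4 is traced through alcohol 3 and ester 2 to methyl 3,5-dihydroxy-4-methoxybenzoate 1, which already has the methyl ether between two equivalent hydroxyls.

**14 to 11 and 12.** The acid is cut at its C=C bond to 4-methoxybenzaldehyde 11 and methyl methoxyacetate 12. An aldol condensation with saponification in the same flask, through ester 13, should give the thermodynamically preferred Z acid.

## Roads not taken

**Alternative 1:** Ring A is built on a finished ring C. The cut is at C4a–C5, and one step earlier at C8–C8a, leading back to the pyranyl-hydroxycyclobutenone A2. A2 would come from a metalated 2-aryl-3-methoxypyranone and an unsymmetrical dialkyl squarate. Heating A2 should open the four-membered ring to a dienylketene, whose ketene carbon closes onto pyranone C5 in a six-electron electrocyclisation; tautomerisation gives the 5,8-hydroquinone A1.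
- Merits: O5 and O8 arrive with the ring, so no late hydroxylation is needed, and the thermolysis uses no reagent. In this respect the route is better than the chosen one, which has to pay for a late Elbs oxidation of typically modest efficiency.
- Weak points: the two squarate carbonyls differ only in a remote methyl versus isopropyl group, so the addition that decides 6-OMe/7-O-isopropyl against the reverse pattern has little bias. A 4-pyranone has to be metalated next to the ring oxygen in the presence of its own carbonyl. After 8-O-acylation, the isopropyl ether of A1 must be cleaved with a boron trihalide beside the aryl ester and a methoxy group ortho to the chelated 5-OH.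
- Comparison: the chosen plan sets against the Elbs step a ring A precursor whose regiochemistry is never in question and a neutral last step.

**Alternative 2:** Ring C is closed by cutting C4–C3 and O1–C2, leading to the fully substituted salicylaldehyde A4 and the ynol ether A5. With [(C5Me5)RhCl2]2 and Cu(OAc)2 the aldehyde C–H of A4 would add to trivalent rhodium under direction by the phenol, A5 would insert, and C–O reductive elimination would give chromone A3.
- Merits: ring C and both of its substituents are set in one convergent step. A3 already carries O8 as a methoxymethyl ether, so the end game would be three steps (acetal removal, acylation, one hydrogenolysis). This is shorter than the five steps that follow the key step here, and it avoids the Elbs oxidation.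
- Weak points: A4 is a hexasubstituted benzene with five oxygens in four different states, and making it regiospecifically would take most of the route. The reacting C–H and the directing OH are both flanked by ortho substituents. A5 is a strongly polarised, hydration-prone alkyne that must insert with the aryl carbon next to oxygen under hot acetate conditions, an orientation that is not secured for alkoxyalkynes.
- Comparison: the chosen plan offers a ring A piece made in six steps from a symmetrical ester with no regiochemical decision, and a known regiochemical rule for its key step.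

**Alternative 3:** C4 is introduced as carbon monoxide by cutting C4a–C4 and C4–C3, leading to aryl iodide A7 and the alpha-methoxy ketone A8. Under Pd(OAc)2 and a bidentate phosphine, zerovalent palladium would insert into the C–I bond of A7, take up carbon monoxide, and acylate the enolate of A8 to give the 2-methoxy-1,3-diketone A6. Acid would then remove both methoxymethyl groups and cyclodehydrate to the flavone with a free 8-OH.
- Merits: three simple components, a cheap one-carbon unit, and an end game of acylation and hydrogenolysis only. In post-key-step economy this is the best of the four routes.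
- Weak points: A7 is di-ortho-substituted and very electron-rich, so oxidative addition and carbon monoxide insertion would be slow and direct arylation of the enolate competes. A6 is more acidic than A8, so it consumes base and can be O-acylated. A7 needs the same long differentiation of five oxygens as A4.
- Comparison: the chosen plan has a short, unambiguous ring A synthesis and a key step without transition metal or gas; it concedes the two extra late steps (5-O-debenzylation and Elbs oxidation).

Key step: step 8

## Route

Step 1
Reactants: 1 methyl 3,5-dihydroxy-4-methoxybenzoate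
Product: 2 methyl 3,5-bis(benzyloxy)-4-methoxybenzoate
Conditions: BnBr, K2CO3, DMF, 60 °C
Reagents that add atoms: benzyl bromide, BrCc1ccccc1
Why: Williamson ether synthesis on two equivalent phenols; the methyl ester is stable to carbonate in DMF.

Step 2
Reactants: 2 methyl 3,5-bis(benzyloxy)-4-methoxybenzoate
Product: 3 [3,5-bis(benzyloxy)-4-methoxyphenyl]methanol
Conditions: LiAlH4, THF, 0 °C to rt
Reagents that add atoms: none
Why: Hydride reduction of an aryl ester to the benzylic alcohol; aryl ethers are inert.

Step 3
Reactants: 3 [3,5-bis(benzyloxy)-4-methoxyphenyl]methanol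
Product: 4 3,5-bis(benzyloxy)-4-methoxybenzaldehyde
Conditions: TEMPO (cat.), PhI(OAc)2, CH2Cl2, rt
Reagents that add atoms: none
Why: Oxoammonium-catalysed oxidation of a benzylic alcohol stops cleanly at the aldehyde; reduction followed by this oxidation is more reliable than partial reduction of the ester.

Step 4
Reactants: 4 3,5-bis(benzyloxy)-4-methoxybenzaldehyde
Product: 6 3,5-bis(benzyloxy)-4-methoxyphenol, via aryl formate 5 (not isolated)
Conditions: mCPBA, CH2Cl2, 0 °C to rt; then K2CO3 (cat.), MeOH, rt
Reagents that add atoms: meta-chloroperbenzoic acid, OOC(=O)c1cccc(Cl)c1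
Why: Baeyer–Villiger oxidation of an electron-rich benzaldehyde, in which the para-methoxy aryl group migrates in preference to hydride, gives formate 5; methanolysis releases the phenol (Dakin-type overall).

Step 5
Reactants: 6 3,5-bis(benzyloxy)-4-methoxyphenol
Product: 7 3,5-bis(benzyloxy)-2-bromo-4-methoxyphenol
Conditions: NBS (1.0 equiv), CH2Cl2, −78 to 0 °C
Reagents that add atoms: N-bromosuccinimide, BrN1C(=O)CCC1=O
Why: Electrophilic bromination ortho to the phenol; the two open positions are equivalent by symmetry, so one equivalent at low temperature should give a single monobromide.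

Step 6
Reactants: 7 3,5-bis(benzyloxy)-2-bromo-4-methoxyphenol
Product: 10 3,5-bis(benzyloxy)-4-methoxy-2-(trimethylsilyl)phenyl trifluoromethanesulfonate, via aryl trimethylsilyl ether 8 (not isolated), via lithium 2-silylphenoxide 9 (not isolated)
Conditions: HMDS, THF, reflux, then evaporate; n-BuLi, THF, −100 °C; Tf2O, −100 °C to rt
Reagents that add atoms: hexamethyldisilazane, C[Si](C)(C)N[Si](C)(C)C; trifluoromethanesulfonic anhydride, O=S(=O)(OS(=O)(=O)C(F)(F)F)C(F)(F)F
Why: Standard one-flask route to ortho-silylaryl triflates: bromine–lithium exchange on 8 is faster than benzylic deprotonation at −100 °C, the aryllithium takes silicon from the neighbouring oxygen (retro-Brook 1,3-shift), and phenoxide 9 is trapped by Tf2O.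

Step 7
Reactants: 11 4-methoxybenzaldehyde; 12 methyl methoxyacetate
Product: 14 (Z)-2-methoxy-3-(4-methoxyphenyl)prop-2-enoic acid, via methyl ester 13 (not isolated)
Conditions: NaOMe, MeOH, reflux; then aq NaOH, reflux; then HCl
Reagents that add atoms: sodium hydroxide, [Na+].[OH-]
Why: Aldol condensation of the ester enolate with a non-enolisable aldehyde and elimination gives the conjugated ester 13 with the aryl group trans to the carboxyl (Z); saponification in the same flask gives the acid, and the alkene geometry is not needed later.

Step 8
Reactants: 10 3,5-bis(benzyloxy)-4-methoxy-2-(trimethylsilyl)phenyl trifluoromethanesulfonate; 14 (Z)-2-methoxy-3-(4-methoxyphenyl)prop-2-enoic acid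
Product: 16 (Z)-1-[2,4-bis(benzyloxy)-6-hydroxy-3-methoxyphenyl]-2-methoxy-3-(4-methoxyphenyl)prop-2-en-1-one, via aryne 15 (not isolated)
Conditions: CsF (4 equiv), THF, 125 °C, sealed tube
Reagents that add atoms: none
Why: Fluoride removes the silyl group of 10 and triflate leaves to give aryne 15; the caesium carboxylate of 14 adds through oxygen to the aryne carbon that becomes C8a, the one remote from the C5 benzyloxy group, because this inductively withdrawing ether polarises the aryne so that negative charge develops at C4a next to it. The aryl anion at C4a then attacks the neighbouring acyl carbon, forming C4–C4a in a four-membered alkoxide that opens to the ortho-acyl phenoxide, so the aryne has inserted into the acyl C–O bond. This is the known insertion of arynes into the C–O bond of carboxylic acids, which has been carried out with cinnamic acids. No ring is closed and no stereocentre is formed; the Z alkene of 14 is carried through and is erased in step 9. The selectivity needed is regiochemical (oxygen to C8a, acyl to C4a), and it is secured by 15 having a single flanking oxygen, C8 being C–H; the more remote methoxy and benzyloxy groups are too far away to override it. The high temperature favours intramolecular acyl capture of the aryl anion over its protonation, which would stop at the aryl ester. The alpha-methoxy group and the anisyl ring both feed electron density to C2, so conjugate closure of the phenoxide onto the enone should be slow and 16 should be isolable.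

Step 9
Reactants: 16 (Z)-1-[2,4-bis(benzyloxy)-6-hydroxy-3-methoxyphenyl]-2-methoxy-3-(4-methoxyphenyl)prop-2-en-1-one
Product: 17 5,7-bis(benzyloxy)-3,6-dimethoxy-2-(4-methoxyphenyl)-4H-chromen-4-one
Conditions: I2 (cat.), DMSO, 130 °C
Reagents that add atoms: none
Why: Iodine–DMSO oxidative cyclisation of a 2'-hydroxychalcone: 6-endo conjugate addition of the phenol closes O1–C2, iodination at C3 and loss of HI give the flavone, and DMSO reoxidises iodide.

Step 10
Reactants: 17 5,7-bis(benzyloxy)-3,6-dimethoxy-2-(4-methoxyphenyl)-4H-chromen-4-one
Product: 18 7-(benzyloxy)-5-hydroxy-3,6-dimethoxy-2-(4-methoxyphenyl)-4H-chromen-4-one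
Conditions: MgBr2·OEt2, toluene–Et2O, 80 °C; aq HCl work-up
Reagents that add atoms: none
Why: Chelation-controlled cleavage of a benzyl ether ortho (peri) to a carbonyl: magnesium bridges C4=O and O5 and bromide removes the benzyl group, while the 7-benzyl ether and the methyl ethers lack this activation.

Step 11
Reactants: 18 7-(benzyloxy)-5-hydroxy-3,6-dimethoxy-2-(4-methoxyphenyl)-4H-chromen-4-one
Product: 20 7-(benzyloxy)-5,8-dihydroxy-3,6-dimethoxy-2-(4-methoxyphenyl)-4H-chromen-4-one, via potassium aryl sulfate 19 (not isolated)
Conditions: K2S2O8, aq KOH, pyridine, 0 °C to rt; then 2 M HCl, 80 °C, under argon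
Reagents that add atoms: potassium peroxodisulfate, [K+].[K+].[O-]S(=O)(=O)OOS(=O)(=O)[O-]
Why: Elbs persulfate oxidation: the 5-phenoxide attacks peroxodisulfate through its para carbon C8, the only unsubstituted ring A position, to give sulfate 19, which warm dilute acid hydrolyses; this nuclear oxidation is the classical way from 5-hydroxyflavones to 5,8-dihydroxyflavones.

Step 12
Reactants: 20 7-(benzyloxy)-5,8-dihydroxy-3,6-dimethoxy-2-(4-methoxyphenyl)-4H-chromen-4-one; 21 isovaleryl chloride
Product: 22 7-(benzyloxy)-5-hydroxy-3,6-dimethoxy-2-(4-methoxyphenyl)-4-oxo-4H-chromen-8-yl 3-methylbutanoate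
Conditions: pyridine, CH2Cl2, 0 °C, under argon
Reagents that add atoms: none
Why: O-acylation of the only non-chelated phenol; the 5-OH is hydrogen-bonded to C4=O and is left alone with about one equivalent of acid chloride at low temperature.

Step 13
Reactants: 22 7-(benzyloxy)-5-hydroxy-3,6-dimethoxy-2-(4-methoxyphenyl)-4-oxo-4H-chromen-8-yl 3-methylbutanoate
Product: 23 5,7-dihydroxy-3,6-dimethoxy-2-(4-methoxyphenyl)-4-oxo-4H-chromen-8-yl 3-methylbutanoate (5,7,8-trihydroxy-3,6,4'-trimethoxyflavone 8-isovalerate)
Conditions: H2 (1 atm), Pd/C, EtOAc, rt
Reagents that add atoms: none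
Why: Hydrogenolysis of an aryl benzyl ether under neutral conditions; the aryl ester and the flavone C2–C3 double bond are not reduced at ambient pressure, and the absence of base disfavours acyl migration from O8 to O7.

## Compound list

1 | methyl 3,5-dihydroxy-4-methoxybenzoate | COC(=O)c1cc(O)c(OC)c(O)c1 | starting material
2 | methyl 3,5-bis(benzyloxy)-4-methoxybenzoate | COC(=O)c1cc(OCc2ccccc2)c(OC)c(OCc2ccccc2)c1 | intermediate
3 | [3,5-bis(benzyloxy)-4-methoxyphenyl]methanol | COc1c(OCc2ccccc2)cc(CO)cc1OCc1ccccc1 | intermediate
4 | 3,5-bis(benzyloxy)-4-methoxybenzaldehyde | COc1c(OCc2ccccc2)cc(C=O)cc1OCc1ccccc1 | intermediate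
5 | 3,5-bis(benzyloxy)-4-methoxyphenyl formate | COc1c(OCc2ccccc2)cc(OC=O)cc1OCc1ccccc1 | intermediate (not isolated)
6 | 3,5-bis(benzyloxy)-4-methoxyphenol | COc1c(OCc2ccccc2)cc(O)cc1OCc1ccccc1 | intermediate
7 | 3,5-bis(benzyloxy)-2-bromo-4-methoxyphenol | COc1c(OCc2ccccc2)cc(O)c(Br)c1OCc1ccccc1 | intermediate
8 | {[3,5-bis(benzyloxy)-2-bromo-4-methoxyphenyl]oxy}trimethylsilane | COc1c(OCc2ccccc2)cc(O[Si](C)(C)C)c(Br)c1OCc1ccccc1 | intermediate (not isolated)
9 | lithium 3,5-bis(benzyloxy)-4-methoxy-2-(trimethylsilyl)phenoxide | COc1c(OCc2ccccc2)cc([O-])c([Si](C)(C)C)c1OCc1ccccc1.[Li+] | intermediate (not isolated)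
10 | 3,5-bis(benzyloxy)-4-methoxy-2-(trimethylsilyl)phenyl trifluoromethanesulfonate | COc1c(OCc2ccccc2)cc(OS(=O)(=O)C(F)(F)F)c([Si](C)(C)C)c1OCc1ccccc1 | intermediate
11 | 4-methoxybenzaldehyde | COc1ccc(C=O)cc1 | starting material
12 | methyl methoxyacetate | COCC(=O)OC | starting material
13 | methyl (Z)-2-methoxy-3-(4-methoxyphenyl)prop-2-enoate | COc1ccc(/C=C(\OC)C(=O)OC)cc1 | intermediate (not isolated)
14 | (Z)-2-methoxy-3-(4-methoxyphenyl)prop-2-enoic acid | COc1ccc(/C=C(\OC)C(=O)O)cc1 | intermediate
15 | 3,5-bis(benzyloxy)-4-methoxy-1,2-didehydrobenzene (aryne) | COC1=C(OCc2ccccc2)C#CC=C1OCc1ccccc1 | intermediate (not isolated)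
16 | (Z)-1-[2,4-bis(benzyloxy)-6-hydroxy-3-methoxyphenyl]-2-methoxy-3-(4-methoxyphenyl)prop-2-en-1-one | COc1ccc(/C=C(\OC)C(=O)c2c(O)cc(OCc3ccccc3)c(OC)c2OCc2ccccc2)cc1 | intermediate
17 | 5,7-bis(benzyloxy)-3,6-dimethoxy-2-(4-methoxyphenyl)-4H-chromen-4-one | COc1ccc(-c2oc3cc(OCc4ccccc4)c(OC)c(OCc4ccccc4)c3c(=O)c2OC)cc1 | intermediate
18 | 7-(benzyloxy)-5-hydroxy-3,6-dimethoxy-2-(4-methoxyphenyl)-4H-chromen-4-one | COc1ccc(-c2oc3cc(OCc4ccccc4)c(OC)c(O)c3c(=O)c2OC)cc1 | intermediate
19 | potassium 7-(benzyloxy)-5-hydroxy-3,6-dimethoxy-2-(4-methoxyphenyl)-4-oxo-4H-chromen-8-yl sulfate | COc1ccc(-c2oc3c(OS(=O)(=O)[O-])c(OCc4ccccc4)c(OC)c(O)c3c(=O)c2OC)cc1.[K+] | intermediate (not isolated)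
20 | 7-(benzyloxy)-5,8-dihydroxy-3,6-dimethoxy-2-(4-methoxyphenyl)-4H-chromen-4-one | COc1ccc(-c2oc3c(O)c(OCc4ccccc4)c(OC)c(O)c3c(=O)c2OC)cc1 | intermediate
21 | isovaleryl chloride (3-methylbutanoyl chloride) | CC(C)CC(=O)Cl | starting material
22 | 7-(benzyloxy)-5-hydroxy-3,6-dimethoxy-2-(4-methoxyphenyl)-4-oxo-4H-chromen-8-yl 3-methylbutanoate | COc1ccc(-c2oc3c(OC(=O)CC(C)C)c(OCc4ccccc4)c(OC)c(O)c3c(=O)c2OC)cc1 | intermediate
23 | 5,7-dihydroxy-3,6-dimethoxy-2-(4-methoxyphenyl)-4-oxo-4H-chromen-8-yl 3-methylbutanoate | COc1ccc(-c2oc3c(OC(=O)CC(C)C)c(O)c(OC)c(O)c3c(=O)c2OC)cc1 | target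

## Step count and risks

Total step count: 13. Longest linear sequence: 12 steps (steps 1 to 6 and 8 to 13, from 1); the acid branch adds one step (step 7).

**Step 8 (key step).** Most likely failure modes:
- protonation of the aryl anion before it captures the acyl group, so that only O-arylation to the aryl ester occurs;
- fluoride attack at sulfur of the crowded triflate, which would return a phenoxide without generating the aryne;
- arylation of the product phenoxide by a second aryne.

In-flask conjugate closure to the flavanone (compound F4 of the step 9 fallback) would do no harm, since step 9 oxidises it to 17 as well.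

Fallback: build the same aryl ketone by an anionic Fries route without an aryne, setting out from bromophenol 7. Acylation with methoxyacetyl chloride (Et3N, CH2Cl2) would give 3,5-bis(benzyloxy)-2-bromo-4-methoxyphenyl methoxyacetate F1. Bromine–lithium exchange (n-BuLi, THF, −100 °C) would trigger the O-to-C acyl shift to 1-[2,4-bis(benzyloxy)-6-hydroxy-3-methoxyphenyl]-2-methoxyethan-1-one F2. Claisen–Schmidt condensation of F2 with aldehyde 11 (KOH, EtOH) would return to the route at chalcone 16.

**Step 11.** Elbs oxidations often stop at low conversion, and the electron-rich hydroquinone can be oxidised further by persulfate or air to quinone and polymeric material. Partial loss of the 7-benzyl group during the acid hydrolysis is a lesser risk.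

Fallback: a two-stage quinone route from 18. Oxidation of the para-unsubstituted phenol with (KSO3)2NO in aqueous KH2PO4–acetone (Teuber oxidation) would give 7-(benzyloxy)-3,6-dimethoxy-2-(4-methoxyphenyl)-4H-chromene-4,5,8-trione F3. Reduction with Na2S2O4 in EtOAc–water would give hydroquinone 20, where the route is rejoined.

**Step 9.** The HI formed at 130 °C may cleave benzyl ethers (loss at O5 would be harmless, loss at O7 would not). The dehydrogenation may also stall after ring closure, because C3 carries a methoxy group.

Fallback: separate ring closure from dehydrogenation, setting out from 16. NaOAc in refluxing EtOH would effect the oxa-Michael closure to 5,7-bis(benzyloxy)-3,6-dimethoxy-2-(4-methoxyphenyl)chroman-4-one F4 (racemic mixture of C2/C3 diastereomers; both centres are removed next). DDQ in refluxing dioxane would dehydrogenate F4 to flavone 17.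

**Step 5.** The very electron-rich phenol may be brominated twice or oxidised by NBS to a quinone with loss of the para-methoxy group.

Fallback: a carbamate-directed ortho-metalation route that avoids an electrophilic halogen, setting out from phenol 6. Isopropyl isocyanate (Et3N cat., CH2Cl2) would give 3,5-bis(benzyloxy)-4-methoxyphenyl N-isopropylcarbamate F5. In-situ N-silylation (TMSOTf, TMEDA), ortho-lithiation (n-BuLi, Et2O, −78 °C) at either of the two equivalent positions and quench with TMSCl would give 3,5-bis(benzyloxy)-4-methoxy-2-(trimethylsilyl)phenyl N-isopropylcarbamate F6. Carbamate cleavage with Et2NH and DBU in MeCN, followed by PhNTf2 in the same flask, would give triflate 10. This bypasses steps 5 and 6.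

**Step 13.** Once O7 is free, the isovaleryl group may migrate from O8 to O7, and prolonged hydrogenation may saturate the C2–C3 double bond.

Fallback: non-reductive Lewis-acid debenzylation of 22 with BCl3 and pentamethylbenzene as cation scavenger in CH2Cl2 at −78 °C. This gives 23 directly and creates no new intermediate.

## Further compounds

F1 | step 8 | 3,5-bis(benzyloxy)-2-bromo-4-methoxyphenyl methoxyacetate | COCC(=O)Oc1cc(OCc2ccccc2)c(OC)c(OCc2ccccc2)c1Br
F2 | step 8 | 1-[2,4-bis(benzyloxy)-6-hydroxy-3-methoxyphenyl]-2-methoxyethan-1-one | COCC(=O)c1c(O)cc(OCc2ccccc2)c(OC)c1OCc1ccccc1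
F3 | step 11 | 7-(benzyloxy)-3,6-dimethoxy-2-(4-methoxyphenyl)-4H-chromene-4,5,8-trione | COc1ccc(cc1)C1=C(OC)C(=O)C2=C(O1)C(=O)C(OCc1ccccc1)=C(OC)C2=O
F4 | step 9 | 5,7-bis(benzyloxy)-3,6-dimethoxy-2-(4-methoxyphenyl)chroman-4-one (racemic mixture of diastereomers) | COc1ccc(C2Oc3cc(OCc4ccccc4)c(OC)c(OCc4ccccc4)c3C(=O)C2OC)cc1
F5 | step 5 | 3,5-bis(benzyloxy)-4-methoxyphenyl N-isopropylcarbamate | CC(C)NC(=O)Oc1cc(OCc2ccccc2)c(OC)c(OCc2ccccc2)c1
F6 | step 5 | 3,5-bis(benzyloxy)-4-methoxy-2-(trimethylsilyl)phenyl N-isopropylcarbamate | CC(C)NC(=O)Oc1cc(OCc2ccccc2)c(OC)c(OCc2ccccc2)c1[Si](C)(C)C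
F0 | step 13 | none | none
A1 | alternative 1 | 5,8-dihydroxy-7-isopropoxy-3,6-dimethoxy-2-(4-methoxyphenyl)-4H-chromen-4-one | COc1ccc(-c2oc3c(O)c(OC(C)C)c(OC)c(O)c3c(=O)c2OC)cc1
A2 | alternative 1 | rac-4-hydroxy-3-isopropoxy-2-methoxy-4-[5-methoxy-6-(4-methoxyphenyl)-4-oxo-4H-pyran-2-yl]cyclobut-2-en-1-one | COC1=C(OC(C)C)C(O)(c2cc(=O)c(OC)c(-c3ccc(OC)cc3)o2)C1=O
A3 | alternative 2 | 5,7-bis(benzyloxy)-3,6-dimethoxy-8-(methoxymethoxy)-2-(4-methoxyphenyl)-4H-chromen-4-one | COCOc1c(OCc2ccccc2)c(OC)c(OCc2ccccc2)c2c(=O)c(OC)c(-c3ccc(OC)cc3)oc12
A4 | alternative 2 | 4,6-bis(benzyloxy)-2-hydroxy-5-methoxy-3-(methoxymethoxy)benzaldehyde | COCOc1c(O)c(C=O)c(OCc2ccccc2)c(OC)c1OCc1ccccc1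
A5 | alternative 2 | 1-methoxy-4-(methoxyethynyl)benzene | COC#Cc1ccc(OC)cc1
A6 | alternative 3 | rac-1-[2,4-bis(benzyloxy)-3-methoxy-5,6-bis(methoxymethoxy)phenyl]-2-methoxy-3-(4-methoxyphenyl)propane-1,3-dione | COCOc1c(C(=O)C(OC)C(=O)c2ccc(OC)cc2)c(OCc2ccccc2)c(OC)c(OCc2ccccc2)c1OCOC
A7 | alternative 3 | 1,3-bis(benzyloxy)-4-iodo-2-methoxy-5,6-bis(methoxymethoxy)benzene | COCOc1c(I)c(OCc2ccccc2)c(OC)c(OCc2ccccc2)c1OCOC
A8 | alternative 3 | 2-methoxy-1-(4-methoxyphenyl)ethan-1-one | COCC(=O)c1ccc(OC)cc1
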